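**Retrosynthetic overview**
1. Lettering: ring A is the catechol ring bound through oxygen to the para-phenylene ring B. Ring C is the second catechol ring and ring D the meta-phenylene ring. In rings A and C, C1 bears the CH2CH2 bridge, C3 and C4 the oxygens, and C5 the aryloxy group.
2. The target comes from a macrocyclic trimethyl ether by BBr3 cleavage. The four benzene rings are bought, and the 19-membered macrocycle is the only ring formed (step 7).
3. The macrocycle is cut at the diaryl ether bond O(ring B)–C5(ring A). In one flask, ring A is dearomatised to an orthoquinol acetate, fluoride frees the ring B phenolate, oxa-1,6-addition closes the ring, and loss of AcOH restores the arene. C5 needs no halogen.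
4. Enabling feature: once C4 of ring A is an sp3 C(OMe)(OAc), C3=O/C2=C1/C6=C5 is a linear dienone. Its β-carbon C1 is blocked by the bridge. Its δ-carbon C5 is the aryloxy carbon and lies next to the leaving group.
5. The seco-phenol comes from a bis(diarylalkyne) by one hydrogenation. The bis(diarylalkyne) is assembled by two alkyne homologation/Sonogashira pairs around one Ullmann coupling (ring D–O–ring C).

Key step: step 7

Assumption: the target has no stereocentre and its macrocycle is taken as conformationally mobile, so no stereochemical element has to be set.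

Step 1
Reactants: 1 3-(benzyloxy)-4-methoxybenzaldehyde (O-benzylisovanillin)
Product: 2 2-(benzyloxy)-4-ethynyl-1-methoxybenzene
Conditions: Ohira-Bestmann reagent (1.2 equiv), K2CO3 (2 equiv), MeOH/THF, rt
Reagents that add atoms: Ohira-Bestmann reagent, dimethyl (1-diazo-2-oxopropyl)phosphonate, COP(=O)(OC)C(=[N+]=[N-])C(C)=O (its diazo carbon becomes the terminal alkyne carbon)
Why: The Seyferth-Gilbert homologation in its Ohira-Bestmann form turns non-enolisable aromatic aldehydes into terminal alkynes under carbonate/methanol conditions that leave aryl benzyl and methyl ethers untouched.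

Step 2
Reactants: 2 2-(benzyloxy)-4-ethynyl-1-methoxybenzene; 3 3-iodophenol
Product: 4 3-{[3-(benzyloxy)-4-methoxyphenyl]ethynyl}phenol
Conditions: PdCl2(PPh3)2 (2 mol%), CuI (4 mol%), Et3N/THF, rt, argon
Reagents that add atoms: none
Why: Sonogashira coupling of an aryl iodide runs at room temperature and tolerates the free phenol, which is meta to the new alkyne and so cannot cyclise onto it.

Step 3
Reactants: 4 3-{[3-(benzyloxy)-4-methoxyphenyl]ethynyl}phenol; 5 3-bromo-4,5-dimethoxybenzaldehyde
Product: 6 3-(3-{[3-(benzyloxy)-4-methoxyphenyl]ethynyl}phenoxy)-4,5-dimethoxybenzaldehyde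
Conditions: CuI (20 mol%), N,N-dimethylglycine hydrochloride (40 mol%), Cs2CO3 (2.5 equiv), 1,4-dioxane, 100 °C
Reagents that add atoms: none
Why: The ligand-accelerated Ullmann diaryl ether synthesis couples phenols with ortho-alkoxy aryl bromides, and the internal alkyne, benzyl ether and non-enolisable aldehyde are inert to CuI/Cs2CO3.

Step 4
Reactants: 6 3-(3-{[3-(benzyloxy)-4-methoxyphenyl]ethynyl}phenoxy)-4,5-dimethoxybenzaldehyde
Product: 7 1-(3-{[3-(benzyloxy)-4-methoxyphenyl]ethynyl}phenoxy)-5-ethynyl-2,3-dimethoxybenzene
Conditions: Ohira-Bestmann reagent (1.3 equiv), K2CO3 (2 equiv), MeOH/THF, rt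
Reagents that add atoms: Ohira-Bestmann reagent, dimethyl (1-diazo-2-oxopropyl)phosphonate, COP(=O)(OC)C(=[N+]=[N-])C(C)=O (its diazo carbon becomes the terminal alkyne carbon)
Why: This is the same Seyferth-Gilbert/Ohira-Bestmann homologation as in step 1, run before the base-labile aryl silyl ether enters the molecule.

Step 5
Reactants: 7 1-(3-{[3-(benzyloxy)-4-methoxyphenyl]ethynyl}phenoxy)-5-ethynyl-2,3-dimethoxybenzene; 8 tert-butyl(4-iodophenoxy)dimethylsilane
Product: 9 bis(diarylalkyne): 7 carrying a 4-(tert-butyldimethylsilyloxy)phenyl group on its terminal alkyne carbon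
Conditions: PdCl2(PPh3)2 (3 mol%), CuI (5 mol%), Et3N/THF, rt to 40 °C, argon
Reagents that add atoms: none
Why: Sonogashira coupling of an aryl iodide needs only an amine base, which leaves the aryl silyl ether in place.

Step 6
Reactants: 9 bis(diarylalkyne)
Product: 10 seco-phenol 5-{2-[3-(5-{2-[4-(tert-butyldimethylsilyloxy)phenyl]ethyl}-2,3-dimethoxyphenoxy)phenyl]ethyl}-2-methoxyphenol
Conditions: H2 (3 atm), 10% Pd/C, EtOAc/THF, rt
Reagents that add atoms: none
Why: Heterogeneous catalytic hydrogenation saturates both diarylalkynes to ethano bridges and hydrogenolyses the single benzyl ether in the same operation, while silyl, methyl and diaryl ethers persist in a non-protic solvent.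

Step 7
Reactants: 10 seco-phenol
Product: 14 macrocyclic monophenol trimethyl ether, via orthoquinol acetate 11 (not isolated), via ammonium phenolate 12 (not isolated), via macrocyclic dienolate 13 (not isolated)
Conditions: PhI(OAc)2 (1.05 equiv), CH2Cl2, −78 to 0 °C; this solution then added by syringe pump to TBAF (3 equiv) in THF, 0 °C to rt, final about 1 mM; aq NH4Cl
Reagents that add atoms: PhI(OAc)2, CC(=O)OI(OC(C)=O)c1ccccc1 (one acetoxy group sits in 11, 12 and 13 and has left again in 14); TBAF, CCCC[N+](CCCC)(CCCC)CCCC.[F-] (its cation is the counter-ion of 12 and 13 only)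
Why: Proposed new method: PhI(OAc)2 engages the only free phenol (O on C3 of ring A) and delivers acetate to the methoxy-bearing ortho carbon C4 (Wessely-type oxidative acetoxylation) to give the 6-acetoxy-6-methoxycyclohexa-2,4-dienone 11; fluoride then strips the silyl group from ring B, the naked phenolate 12 adds through oxygen to the δ-carbon C5 (oxa-1,6-addition, 19-endo-trig), and the dienolate 13 loses H from C5 and acetate from C4 to restore the arene. The closest known reaction type is the fluoride-triggered intramolecular oxa-conjugate addition of silyl-masked alcohols to orthoquinol acetates, which rearomatises by loss of acetic acid to give benzo-fused oxygen rings; new here are a phenolate as nucleophile, the δ-position as acceptor and a macrocyclic ring size. Site selectivity rests on the substitution pattern: the β-carbon C1 carries the ethano bridge, so an adduct there has no hydrogen to lose and reverts, whereas the adduct at C5 lies next to the leaving group and aromatises irreversibly. The oxidation is chemoselective because ring B is silylated and rings C and D bear no free phenol, and the methoxy group on C4 directs the acetate to that carbon rather than to C2 or C6. O-attack over C-attack is favoured by the tetrabutylammonium counter-ion in an aprotic medium, and ring closure over oligomerisation or Diels-Alder dimerisation of the dienone by slow addition at high dilution. The stereocentres at C4 and C5 in 11 to 13 are transient, form as mixtures and vanish on aromatisation, so no stereocontrol is needed.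

Step 8
Reactants: 14 macrocyclic monophenol trimethyl ether
Product: 15 target CNP0511668.0
Conditions: BBr3 (8 equiv), CH2Cl2, −78 °C to rt; degassed ice-water, argon
Reagents that add atoms: none
Why: BBr3 ether cleavage (boron-oxygen complexation, then bromide SN2 at methyl) removes all three methyl groups and cannot cleave the diaryl ethers, which offer no sp3 carbon; it is the customary last step for bis(bibenzyl) methyl ethers.

**Compound list**
1 | 3-(benzyloxy)-4-methoxybenzaldehyde | COc1ccc(C=O)cc1OCc1ccccc1 | starting material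
2 | 2-(benzyloxy)-4-ethynyl-1-methoxybenzene | COc1ccc(C#C)cc1OCc1ccccc1 | intermediate
3 | 3-iodophenol | Oc1cccc(I)c1 | starting material
4 | 3-{[3-(benzyloxy)-4-methoxyphenyl]ethynyl}phenol | COc1ccc(C#Cc2cccc(O)c2)cc1OCc1ccccc1 | intermediate
5 | 3-bromo-4,5-dimethoxybenzaldehyde | COc1cc(C=O)cc(Br)c1OC | starting material
6 | 3-(3-{[3-(benzyloxy)-4-methoxyphenyl]ethynyl}phenoxy)-4,5-dimethoxybenzaldehyde | COc1ccc(C#Cc2cccc(Oc3cc(C=O)cc(OC)c3OC)c2)cc1OCc1ccccc1 | intermediate
7 | 1-(3-{[3-(benzyloxy)-4-methoxyphenyl]ethynyl}phenoxy)-5-ethynyl-2,3-dimethoxybenzene | COc1ccc(C#Cc2cccc(Oc3cc(C#C)cc(OC)c3OC)c2)cc1OCc1ccccc1 | intermediate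
8 | tert-butyl(4-iodophenoxy)dimethylsilane | CC(C)(C)[Si](C)(C)Oc1ccc(I)cc1 | starting material
9 | bis(diarylalkyne), ring A O-benzyl, ring B O-TBS | COc1ccc(C#Cc2cccc(Oc3cc(C#Cc4ccc(O[Si](C)(C)C(C)(C)C)cc4)cc(OC)c3OC)c2)cc1OCc1ccccc1 | intermediate
10 | seco-phenol (ring A 3-OH, 4-OMe; ring C 3,4-di-OMe; ring B O-TBS) | COc1ccc(CCc2cccc(Oc3cc(CCc4ccc(O[Si](C)(C)C(C)(C)C)cc4)cc(OC)c3OC)c2)cc1O | intermediate
11 | orthoquinol acetate: ring A as racemic 6-acetoxy-6-methoxy-3-alkylcyclohexa-2,4-dien-1-one | COC1(OC(C)=O)C=CC(CCc2cccc(Oc3cc(CCc4ccc(O[Si](C)(C)C(C)(C)C)cc4)cc(OC)c3OC)c2)=CC1=O | intermediate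
12 | tetrabutylammonium phenolate of desilylated 11 | COC1(OC(C)=O)C=CC(CCc2cccc(Oc3cc(CCc4ccc([O-])cc4)cc(OC)c3OC)c2)=CC1=O.CCCC[N+](CCCC)(CCCC)CCCC | intermediate
13 | macrocyclic dienolate (1,6-adduct; diastereomer mixture at C4 and C5 of ring A), tetrabutylammonium salt | COC1(OC(C)=O)C([O-])=CC2=CC1Oc1ccc(cc1)CCc1cc(OC)c(OC)c(c1)Oc1cccc(c1)CC2.CCCC[N+](CCCC)(CCCC)CCCC | intermediate
14 | macrocyclic monophenol trimethyl ether (ring A 3-OH, 4-OMe; ring C 3,4-di-OMe) | COc1c(O)cc2cc1Oc1ccc(cc1)CCc1cc(OC)c(OC)c(c1)Oc1cccc(c1)CC2 | intermediate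
15 | CNP0511668.0 | Oc1cc2cc(c1O)Oc1ccc(cc1)CCc1cc(O)c(O)c(c1)Oc1cccc(c1)CC2 | target

**Total step count:** 8. **Longest linear sequence:** 8 (1 to 15).

**Steps most likely to fail**

Step 7.
- What may go wrong: attack at the δ-carbon next to the quaternary C4 may be slow. The phenolate could then instead take the acetyl group (acyl transfer), or enolise the dienone toward the benzylic CH2. The dienone could also dimerise by Diels-Alder reaction or oligomerise before the ring closes.
- Fallback: it sets out from 5, comes back at 15, and uses known chemistry only. Ring A is bought with its leaving group, and the same O–C5 bond is closed by an intramolecular Ullmann reaction.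
- Aldehyde 5 is homologated with the Ohira-Bestmann reagent to 1-bromo-5-ethynyl-2,3-dimethoxybenzene F1.
- Sonogashira coupling of F1 with 3 at room temperature (iodide before bromide) should give 3-[(3-bromo-4,5-dimethoxyphenyl)ethynyl]phenol F2.
- Ullmann coupling of F2 with purchased 3-iodo-4,5-dimethoxybenzaldehyde F3 follows (CuI, N,N-dimethylglycine, Cs2CO3, dioxane, 80 °C). The iodide reacts faster than the hindered bromide, which should give 3-{3-[(3-bromo-4,5-dimethoxyphenyl)ethynyl]phenoxy}-4,5-dimethoxybenzaldehyde F4.
- A second homologation gives the terminal alkyne 1-bromo-5-{[3-(5-ethynyl-2,3-dimethoxyphenoxy)phenyl]ethynyl}-2,3-dimethoxybenzene F5.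
- Sonogashira coupling with purchased 4-iodophenol F6 gives the bromo bis(diarylalkyne) phenol F7.
- Diimide (TsNHNH2, NaOAc, DME/water, reflux) saturates both alkynes without touching the C–Br bond and gives the bromo seco-phenol F8.
- Intramolecular Ullmann macrocyclisation follows (CuO, K2CO3, pyridine, high dilution, reflux). This ring closure is established for diaryl ether cyclophanes, and it should give the macrocyclic tetramethyl ether F9.
- BBr3 then converts F9 into 15.

Step 3.
- What may go wrong: activation of the electron-rich bromide flanked by a methoxy group may be sluggish. Hydrodebromination and slow degradation of the aldehyde on long heating could then take over.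
- Fallback: it sets out from 2, comes back at 6, and reverses the polarity of the ether coupling, so that the halide sits on the unhindered ring D.
- Alkyne 2 is coupled at room temperature (Sonogashira, iodide before bromide) with purchased 1-bromo-3-iodobenzene F10 to give 2-(benzyloxy)-4-[(3-bromophenyl)ethynyl]-1-methoxybenzene F11.
- A palladium-catalysed Buchwald-Hartwig diaryl ether synthesis (Pd(OAc)2, t-BuXPhos, K3PO4, toluene, 100 °C) of F11 with purchased 3-hydroxy-4,5-dimethoxybenzaldehyde F12 should then give 6.

Step 8.
- What may go wrong: cleavage of the flanked methoxy groups may be incomplete. The two liberated catechols may also suffer air oxidation during aqueous work-up and chromatography.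
- Fallback: it sets out from 14, comes back at 15, and changes what is isolated, so the free bis-catechol is never worked up or chromatographed.
- After BBr3, the mixture is quenched with MeOH and evaporated.
- The residue is peracetylated (Ac2O, pyridine) to the macrocyclic tetraacetate F13, which is stable, can be purified, and allows under-cleaved material to be separated and recycled.
- Acid methanolysis under argon (catalytic HCl in degassed MeOH, rt) followed by evaporation should release 15 without chromatography.

**Further compounds**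
F1 | step 7 | 1-bromo-5-ethynyl-2,3-dimethoxybenzene | COc1cc(C#C)cc(Br)c1OC
F2 | step 7 | 3-[(3-bromo-4,5-dimethoxyphenyl)ethynyl]phenol | COc1cc(C#Cc2cccc(O)c2)cc(Br)c1OC
F3 | step 7 | 3-iodo-4,5-dimethoxybenzaldehyde (purchased) | COc1cc(C=O)cc(I)c1OC
F4 | step 7 | 3-{3-[(3-bromo-4,5-dimethoxyphenyl)ethynyl]phenoxy}-4,5-dimethoxybenzaldehyde | COc1cc(C#Cc2cccc(Oc3cc(C=O)cc(OC)c3OC)c2)cc(Br)c1OC
F5 | step 7 | 1-bromo-5-{[3-(5-ethynyl-2,3-dimethoxyphenoxy)phenyl]ethynyl}-2,3-dimethoxybenzene | COc1cc(C#Cc2cccc(Oc3cc(C#C)cc(OC)c3OC)c2)cc(Br)c1OC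
F6 | step 7 | 4-iodophenol (purchased) | Oc1ccc(I)cc1
F7 | step 7 | bromo bis(diarylalkyne) phenol | COc1cc(C#Cc2cccc(Oc3cc(C#Cc4ccc(O)cc4)cc(OC)c3OC)c2)cc(Br)c1OC
F8 | step 7 | bromo seco-phenol | COc1cc(CCc2cccc(Oc3cc(CCc4ccc(O)cc4)cc(OC)c3OC)c2)cc(Br)c1OC
F9 | step 7 | macrocyclic tetramethyl ether | COc1cc2cc(c1OC)Oc1ccc(cc1)CCc1cc(OC)c(OC)c(c1)Oc1cccc(c1)CC2
F10 | step 3 | 1-bromo-3-iodobenzene (purchased) | Brc1cccc(I)c1
F11 | step 3 | 2-(benzyloxy)-4-[(3-bromophenyl)ethynyl]-1-methoxybenzene | COc1ccc(C#Cc2cccc(Br)c2)cc1OCc1ccccc1
F12 | step 3 | 3-hydroxy-4,5-dimethoxybenzaldehyde (purchased) | COc1cc(C=O)cc(O)c1OC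
F13 | step 8 | macrocyclic tetraacetate | CC(=O)Oc1cc2cc(c1OC(C)=O)Oc1ccc(cc1)CCc1cc(OC(C)=O)c(OC(C)=O)c(c1)Oc1cccc(c1)CC2
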